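**Strategy.** Labels: ring carbons C1–C10; C7 bears C11(=C13H2)–C12(=O)–O1, and O1 sits on C8. Everything rests on cutting O1–C8 and C11–C12, which leaves carbon dioxide. The key step exploits the trans-disposed oxygens on C8 and C9 next to C7 in the ten-membered ring: both are read as one cis-C8–C9 epoxide. A 1-bromovinyl group on C7 is lithiated and carboxylated, and the new acrylic acid opens the epoxide at C8 with inversion, closing the cis-fused γ-lactone and freeing the C9 hydroxyl in one flask. The precursor is a ten-membered carbocycle carrying both epoxides, built by asymmetric allylboration, Sharpless epoxidation and ring-closing metathesis.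

Key step: step 14

Remark (assumption): the labels C1–C13 and O1 are labels only, and the (R)-configured phosphoric acid in step 8 is assumed to direct Re-face attack on the enal as it does on aryl aldehydes (otherwise its antipode is used).

Step 1
Reactants: 1 (R)-β-citronellene
Product: 2 (4R)-4-methylhex-5-en-1-ol
Conditions: O3 (1 equiv), CH2Cl2/MeOH, −78 °C; then NaBH4, −78 → 0 °C
Reagents that add atoms: ozone, O=[O+][O-]
Why: Ozonolysis with one equivalent should cleave only the electron-rich trisubstituted olefin, and borohydride reduces the ozonide to the primary alcohol, leaving the vinyl group and the chiral-pool stereocenter (future C10) untouched.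

Step 2
Reactants: 2 (4R)-4-methylhex-5-en-1-ol
Product: 3 (3R)-6-bromo-3-methylhex-1-ene
Conditions: CBr4, PPh3, CH2Cl2, 0 °C
Reagents that add atoms: carbon tetrabromide, BrC(Br)(Br)Br
Why: The Appel reaction converts the unhindered primary alcohol into the bromide by SN2 displacement, remote from the stereocenter.

Step 3
Reactants: 3 (3R)-6-bromo-3-methylhex-1-ene, 4 ethyl but-2-ynoate
Product: 5 ethyl (2E,7R)-3,7-dimethylnona-2,8-dienoate
Conditions: Mg, THF; CuBr·SMe2, −40 °C; then 4, −78 °C; aq. NH4Cl
Reagents that add atoms: none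
Why: Grignard formation, transmetalation to the organocopper and syn-carbocupration of the ynoate at low temperature should place the new chain trans to the ester, setting the E-trisubstituted olefin (future C4=C5).

Step 4
Reactants: 5 ethyl (2E,7R)-3,7-dimethylnona-2,8-dienoate
Product: 6 (2E,7R)-3,7-dimethylnona-2,8-dien-1-ol
Conditions: i-Bu2AlH, CH2Cl2, −78 °C; aq. potassium sodium tartrate
Reagents that add atoms: none
Why: The aluminium hydride reduces the enoate by 1,2-addition only, so the olefin geometry is kept.

Step 5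
Reactants: 6 (2E,7R)-3,7-dimethylnona-2,8-dien-1-ol
Product: 7 (2E,7R)-3,7-dimethylnona-2,8-dienal
Conditions: MnO2, CH2Cl2, 23 °C
Reagents that add atoms: none
Why: Allylic oxidation with MnO2 is selective for the allylic alcohol and should not erode the E geometry.

Step 6
Reactants: 8 (Z)-1,2-dichloroethene, 9 ethynyltrimethylsilane
Product: 10 [(3Z)-4-chlorobut-3-en-1-yn-1-yl]trimethylsilane
Conditions: Pd(PPh3)4 (cat.), CuI (cat.), n-BuNH2, Et2O, 23 °C, excess 8
Reagents that add atoms: none
Why: Sonogashira coupling proceeds with retention of the Z geometry, and the excess of dichloroethene suppresses double coupling.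

Step 7
Reactants: 10 [(3Z)-4-chlorobut-3-en-1-yn-1-yl]trimethylsilane, 11 2-(iodomethyl)-4,4,5,5-tetramethyl-1,3,2-dioxaborolane
Product: 12 4,4,5,5-tetramethyl-2-[(2Z)-5-(trimethylsilyl)pent-2-en-4-yn-1-yl]-1,3,2-dioxaborolane
Conditions: Zn, THF; then 10, Pd(OAc)2 (cat.), SPhos, THF, 50 °C
Reagents that add atoms: none
Why: Zinc insertion gives the borylmethylzinc iodide, and Negishi coupling with the alkenyl chloride should give the Z-configured γ-alkynyl allylboronate with retention of geometry.

Step 8
Reactants: 7 (2E,7R)-3,7-dimethylnona-2,8-dienal, 12 the Z-allylboronate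
Product: 14 (3R,4S,5E,10R)-3-ethynyl-6,10-dimethyldodeca-1,5,11-trien-4-ol, via O-boryl silylalkyne adduct 13 (not isolated)
Conditions: (R)-3,3'-bis(2,4,6-triisopropylphenyl)-1,1'-binaphthyl-2,2'-diyl hydrogen phosphate (5 mol%), 4 Å MS, toluene, −30 °C; then K2CO3, MeOH, 23 °C
Reagents that add atoms: none
Why: Chiral phosphoric acid-catalysed allylboration through a closed chair transition state should set C6 by Re-face attack (catalyst control) and C7 syn to it (the Z γ-alkynyl group sits axial), and methanolysis then removes the O-boryl and C-silyl groups.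

Step 9
Reactants: 14 (3R,4S,5E,10R)-3-ethynyl-6,10-dimethyldodeca-1,5,11-trien-4-ol
Product: 15 (3S,4S,5E,10R)-3-(1-bromoethenyl)-6,10-dimethyldodeca-1,5,11-trien-4-ol
Conditions: i-Bu2AlH (2.4 equiv), Ni(dppp)Cl2 (3 mol%), THF, 0 → 22 °C; then NBS, −20 °C; aq. potassium sodium tartrate
Reagents that add atoms: N-bromosuccinimide, O=C1CCC(=O)N1Br
Why: Nickel-catalysed α-selective hydroalumination of the terminal alkyne (the alcohol is carried as its aluminium alkoxide) puts aluminium on the internal carbon, and bromodealumination with retention should give the 2-bromoalkene without touching the olefins.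

Step 10
Reactants: 15 (3S,4S,5E,10R)-3-(1-bromoethenyl)-6,10-dimethyldodeca-1,5,11-trien-4-ol
Product: 16 (1R,2S)-2-(1-bromoethenyl)-1-{(2R,3R)-3-methyl-3-[(4R)-4-methylhex-5-en-1-yl]oxiran-2-yl}but-3-en-1-ol
Conditions: Ti(OiPr)4 (20 mol%), D-(−)-diisopropyl tartrate (24 mol%), t-BuOOH, 4 Å MS, CH2Cl2, −20 °C
Reagents that add atoms: tert-butyl hydroperoxide, CC(C)(C)OO
Why: Sharpless asymmetric epoxidation in the matched sense should deliver oxygen to the face of the E C4=C5 olefin on which the C6 carbinol hydrogen lies, giving the erythro (4R,5R)-epoxy alcohol, while olefins that are not allylic to the hydroxyl stay untouched.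

Step 11
Reactants: 16 the epoxy alcohol
Product: 17 triethylsilyl ether of 16
Conditions: Et3SiOTf, 2,6-lutidine, CH2Cl2, −78 °C
Reagents that add atoms: triethylsilyl trifluoromethanesulfonate, CC[Si](CC)(CC)OS(=O)(=O)C(F)(F)F
Why: Silylation of the C6 hydroxyl at low temperature with a hindered base protects it through the organolithium and acylation steps without opening the neighbouring epoxide.

Step 12
Reactants: 17 triethylsilyl ether of 16
Product: 18 (1R,2R,3S,4Z,6R,10R)-3-(1-bromoethenyl)-6,10-dimethyl-2-[(triethylsilyl)oxy]-11-oxabicyclo[8.1.0]undec-4-ene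
Conditions: second-generation Grubbs catalyst (10 mol%), CH2Cl2 (1 mM), 40 °C
Reagents that add atoms: none
Why: Ring-closing metathesis of the two monosubstituted vinyl groups (the 1-bromovinyl olefin is too hindered and electron-poor to engage) should close the ten-membered ring at high dilution, and the Z C8=C9 olefin is expected because a ring that already holds the trans-fused epoxide accommodates a cis olefin with less strain.

Step 13
Reactants: 18 the Z-cyclodecene
Product: 19 (1R,2R,3S,4S,6R,7R,11R)-3-(1-bromoethenyl)-7,11-dimethyl-2-[(triethylsilyl)oxy]-5,12-dioxatricyclo[9.1.0.0^4,6]dodecane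
Conditions: mCPBA (1.2 equiv), CH2Cl2, 0 °C
Reagents that add atoms: 3-chloroperbenzoic acid, OOC(=O)c1cccc(Cl)c1
Why: Prilezhaev epoxidation of the only electron-rich olefin should occur, with C7–H eclipsing the olefin to relieve A1,3 strain, on the face anti to the C6 ring branch with its bulky silyloxy group and syn to the flat 1-bromovinyl group, giving the (8S,9R) cis-epoxide trans to the C7 substituent.

Step 14
Reactants: 19 the bis-epoxide
Product: 22 silyl-protected hydroxy lactone (4R,5R,6R,7S,8R,9R,10R), via vinyllithium 20 (not isolated), via epoxy acid 21 (not isolated)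
Conditions: t-BuLi (2.1 equiv), THF/Et2O, −78 °C; CO2 (gas), −78 → −20 °C; then AcOH, −20 → 30 °C
Reagents that add atoms: carbon dioxide, O=C=O
Why: Bromine–lithium exchange at the 1-bromovinyl group gives vinyllithium 20, which adds to CO2 to form the C11–C12 bond, and after protonation the acrylic acid 21 opens the adjacent cis-epoxide at C8 to form the O1–C8 bond. The closest known reaction types are the carboxylation of alkenyllithiums and the lactonization of γ,δ-epoxy acids. The γ-lactone ring (O1, C8, C7, C11, C12) closes in the 5-exo-tet mode. C8 is set by inversion, since backside attack anti to the epoxide oxygen is possible because the C7 acrylate and the epoxide are trans on the ring, which makes the lactone cis-fused, and C9 keeps the epoxide oxygen as the free hydroxyl with retention. The step needs attack at C8 and not at C9 (6-endo) or at C5 of the 4,5-epoxide (6-exo): the five-membered closure is kinetically preferred, C5 is flanked by the quaternary C4 and the silyloxy-bearing C6, and acetic acid is too weak to ionize the trisubstituted epoxide. Carboxylation at −78 °C is meant to outrun 3-exo attack of the vinyllithium on C8.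

Step 15
Reactants: 22 silyl-protected hydroxy lactone, 23 3-methylbut-2-enoyl chloride
Product: 24 silyl-protected target (C9 3-methylbut-2-enoate)
Conditions: pyridine, DMAP (cat.), CH2Cl2, 0 → 23 °C
Reagents that add atoms: none
Why: Acylation of the only free hydroxyl (C9) under mild nucleophilic catalysis installs the senecioate, and pyridine as base avoids deconjugation of the acyl chloride.

Step 16
Reactants: 24 silyl-protected target
Product: 25 target CNP0214930.1
Conditions: HF·pyridine, pyridine, THF, 0 °C
Reagents that add atoms: none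
Why: Buffered fluoride desilylation frees the C6 hydroxyl without opening the epoxide or adding to the α-methylene lactone.

**Compound list**

1 | (R)-β-citronellene, (3R)-3,7-dimethylocta-1,6-diene | C=C[C@H](C)CCC=C(C)C | starting material
2 | (4R)-4-methylhex-5-en-1-ol | C=C[C@H](C)CCCO | intermediate
3 | (3R)-6-bromo-3-methylhex-1-ene | C=C[C@H](C)CCCBr | intermediate
4 | ethyl but-2-ynoate | CC#CC(=O)OCC | starting material
5 | ethyl (2E,7R)-3,7-dimethylnona-2,8-dienoate | C=C[C@H](C)CCC/C(C)=C/C(=O)OCC | intermediate
6 | (2E,7R)-3,7-dimethylnona-2,8-dien-1-ol | C=C[C@H](C)CCC/C(C)=C/CO | intermediate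
7 | (2E,7R)-3,7-dimethylnona-2,8-dienal | C=C[C@H](C)CCC/C(C)=C/C=O | intermediate
8 | (Z)-1,2-dichloroethene | Cl/C=C\Cl | starting material
9 | ethynyltrimethylsilane | C#C[Si](C)(C)C | starting material
10 | [(3Z)-4-chlorobut-3-en-1-yn-1-yl]trimethylsilane | C[Si](C)(C)C#C/C=C\Cl | intermediate
11 | 2-(iodomethyl)-4,4,5,5-tetramethyl-1,3,2-dioxaborolane | ICB1OC(C)(C)C(C)(C)O1 | starting material
12 | 4,4,5,5-tetramethyl-2-[(2Z)-5-(trimethylsilyl)pent-2-en-4-yn-1-yl]-1,3,2-dioxaborolane | C[Si](C)(C)C#C/C=C\CB1OC(C)(C)C(C)(C)O1 | intermediate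
13 | O-(pinacolboryl) ether of (3R,4S,5E,10R)-6,10-dimethyl-3-[(trimethylsilyl)ethynyl]dodeca-1,5,11-trien-4-ol | C=C[C@H](C)CCC/C(C)=C/[C@H](OB1OC(C)(C)C(C)(C)O1)[C@H](C=C)C#C[Si](C)(C)C | intermediate (not isolated)
14 | (3R,4S,5E,10R)-3-ethynyl-6,10-dimethyldodeca-1,5,11-trien-4-ol | C=C[C@H](C)CCC/C(C)=C/[C@H](O)[C@H](C=C)C#C | intermediate
15 | (3S,4S,5E,10R)-3-(1-bromoethenyl)-6,10-dimethyldodeca-1,5,11-trien-4-ol | C=C[C@H](C)CCC/C(C)=C/[C@H](O)[C@H](C=C)C(Br)=C | intermediate
16 | (1R,2S)-2-(1-bromoethenyl)-1-{(2R,3R)-3-methyl-3-[(4R)-4-methylhex-5-en-1-yl]oxiran-2-yl}but-3-en-1-ol | C=C[C@H](C)CCC[C@@]1(C)O[C@@H]1[C@H](O)[C@H](C=C)C(Br)=C | intermediate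
17 | triethylsilyl ether of 16 | C=C[C@H](C)CCC[C@@]1(C)O[C@@H]1[C@H](O[Si](CC)(CC)CC)[C@H](C=C)C(Br)=C | intermediate
18 | (1R,2R,3S,4Z,6R,10R)-3-(1-bromoethenyl)-6,10-dimethyl-2-[(triethylsilyl)oxy]-11-oxabicyclo[8.1.0]undec-4-ene; labels (4R,5R,6R,7S,8Z,10R) | C=C(Br)[C@H]1/C=C\[C@H](C)CCC[C@@]2(C)O[C@@H]2[C@@H]1O[Si](CC)(CC)CC | intermediate
19 | (1R,2R,3S,4S,6R,7R,11R)-3-(1-bromoethenyl)-7,11-dimethyl-2-[(triethylsilyl)oxy]-5,12-dioxatricyclo[9.1.0.0^4,6]dodecane; labels (4R,5R,6R,7S,8S,9R,10R) | C=C(Br)[C@H]1[C@@H]2O[C@@H]2[C@H](C)CCC[C@@]3(C)O[C@@H]3[C@@H]1O[Si](CC)(CC)CC | intermediate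
20 | vinyllithium from 19 (Li in place of Br on C11) | [Li]C(=C)[C@H]1[C@@H]2O[C@@H]2[C@H](C)CCC[C@@]3(C)O[C@@H]3[C@@H]1O[Si](CC)(CC)CC | intermediate (not isolated)
21 | 2-substituted acrylic acid from 20 (CO2H on C11, both epoxides intact) | C=C(C(=O)O)[C@H]1[C@@H]2O[C@@H]2[C@H](C)CCC[C@@]3(C)O[C@@H]3[C@@H]1O[Si](CC)(CC)CC | intermediate (not isolated)
22 | (4R,5R,6R,7S,8R,9R,10R)-4,5-epoxy-9-hydroxy-6-[(triethylsilyl)oxy]-11(13)-en-12,8-olide of the C1–C10 ring (labels of the overview; cis-fused α-methylene-γ-lactone) | C=C1C(=O)O[C@H]2[C@H](O)[C@H](C)CCC[C@@]3(C)O[C@@H]3[C@H](O[Si](CC)(CC)CC)[C@@H]12 | intermediate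
23 | 3-methylbut-2-enoyl chloride | CC(C)=CC(=O)Cl | starting material
24 | 9-O-(3-methylbut-2-enoyl) derivative of 22, (4R,5R,6R,7S,8R,9R,10R) | C=C1C(=O)O[C@H]2[C@H](OC(=O)C=C(C)C)[C@H](C)CCC[C@@]3(C)O[C@@H]3[C@H](O[Si](CC)(CC)CC)[C@@H]12 | intermediate
25 | CNP0214930.1, (4R,5R,6R,7R,8R,9R,10R)-4,5-epoxy-6-hydroxy-9-(3-methylbut-2-enoyloxy)-11(13)-en-12,8-olide (labels of the overview) | C=C1C(=O)O[C@H]2[C@H](OC(=O)C=C(C)C)[C@H](C)CCC[C@@]3(C)O[C@@H]3[C@H](O)[C@@H]12 | target

**Totals.** 16 steps in all; the longest linear sequence is 14 steps (steps 1–5 and 8–16).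

**Steps most likely to fail**

1. Step 12 (ring closure). The diene may oligomerize by intermolecular metathesis, or close to the E olefin, which would lead to the wrong diol relationship. Fallback, from 17 back to 18: ozonolysis of the two monosubstituted vinyl groups (O3, CH2Cl2, −78 °C; Me2S; the electron-poor 1-bromovinyl group should be spared) should give the dialdehyde F1. Intramolecular pinacol coupling (SmI2, THF, high dilution, −78 → 0 °C) should give the ring cis-diol F2 (either cis-diol converges). Thiocarbonyldiimidazole (toluene, 80 °C) should give the cyclic thionocarbonate F3. Corey–Winter olefination with 1,3-dimethyl-2-phenyl-1,3,2-diazaphospholidine at 40 °C is a stereospecific syn elimination and should return the Z olefin 18.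

2. Step 13 (epoxidation of C8=C9). Oxygen may be transferred to the other olefin face, syn to the C6 branch. Fallback, from 18 back to 19: NBS in aqueous THF at 0 °C puts the bromonium ion on the face the peracid would have chosen, and anti attack of water should give the bromohydrin F4 together with its regioisomer F5. K2CO3 in MeOH closes either bromohydrin with inversion at the bromine-bearing carbon, which places the epoxide on the opposite face and gives 19.

3. Step 14 (key step). The vinyllithium may be consumed by attack on the neighbouring epoxide before carboxylation, or the exchange may be incomplete. Fallback, from 19 back to 22: hydroxycarbonylation of the alkenyl bromide with Pd(OAc)2 (cat.), Xantphos, CO (1 atm), H2O and Et3N in dioxane at 60 °C should give acid 21 as its triethylammonium salt without any carbanion, and acidification with AcOH should lactonize it to 22. This fallback makes no compound outside the list (F0).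

**Further compounds**

F1 | step 12 | dialdehyde from double ozonolysis of 17 (CHO on C7 and on C10 in place of the two vinyl groups) | O=C[C@H](C)CCC[C@@]1(C)O[C@@H]1[C@H](O[Si](CC)(CC)CC)[C@H](C=O)C(Br)=C
F2 | step 12 | ring cis-8,9-diol from pinacol coupling of F1 (one cis-diol shown) | C=C(Br)[C@H]1[C@H](O)[C@H](O)[C@H](C)CCC[C@@]2(C)O[C@@H]2[C@@H]1O[Si](CC)(CC)CC
F3 | step 12 | cyclic 8,9-thionocarbonate of F2 | C=C(Br)[C@H]1[C@@H]2OC(=S)O[C@@H]2[C@H](C)CCC[C@@]3(C)O[C@@H]3[C@@H]1O[Si](CC)(CC)CC
F4 | step 13 | bromohydrin of 18 with Br on C8 and OH on C9 (anti) | C=C(Br)[C@H]1[C@@H](Br)[C@H](O)[C@H](C)CCC[C@@]2(C)O[C@@H]2[C@@H]1O[Si](CC)(CC)CC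
F5 | step 13 | regioisomeric bromohydrin of 18 with OH on C8 and Br on C9 (anti) | C=C(Br)[C@H]1[C@H](O)[C@@H](Br)[C@H](C)CCC[C@@]2(C)O[C@@H]2[C@@H]1O[Si](CC)(CC)CC
F0 | step 14 | none | none
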